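- In a one-step world the electrophile, at 20 mM against 22.0 mM of nucleophile, was the limiting reagent, and I expected each flask to end with it gone.

| setting | delta | epsilon | north-east | south |
|---|---|---|---|---|
| electrophile | 20 mM | 20 mM | 20 mM | 20 mM |
| nucleophile | 22 mM | 22 mM | 22.0 mM | 22.0 mM |
| free base | 5.3 mM | 12 mM | 10.0 mM | 20.0 mM |
| remark | run made earlier | run made earlier |  |  |
| time |  |  | 80 min | 80 min |

| run | time / min | electrophile / % | target / % |
|---|---|---|---|
| delta | 2.00 | 52 | 48 |
| delta | 6.00 | 35 | 64 |
| delta | 12.0 | 32 | 67 |
| delta | 15.0 | 31 | 72 |
| delta | 25.0 | 28 | 67 |
| delta | 30.0 | 29 | 74 |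
| delta | 40.0 | 27 | 67 |
| epsilon | 3.00 | 44 | 57 |
| epsilon | 5.00 | 36 | 64 |
| epsilon | 8.00 | 28 | 75 |
| epsilon | 12.0 | 23 | 80 |
| epsilon | 15.0 | 18 | 81 |
| epsilon | 25.0 | 16 | 86 |
| epsilon | 40.0 | 12 | 80 |

(readings scatter by 2 percentage points)

- the earlier runs were read with a standard deviation of 2 percentage points

- part of the electrophile that has reacted at the end, north-east
- part of the electrophile that has reacted at the end, south
- what raising the concentration of free base from its lowest to its highest value here does to the part of the electrophile that has reacted (changes below 5 percentage points count as none) (it falls / it rises / no change)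

- You took delta for merely slow, but I could not: its electrophile reached 52% by 2.00 min, then went from 31% at 15.0 min to 27% at 40.0 min, against a scatter of 2 points.
- So I followed one nucleophile molecule, which I supposed had two fates: it couples, or it takes a proton and goes dead. Each coupling frees one acid; I assumed the free base takes that first and nucleophile afterwards, so past that point each coupling costs two nucleophiles.
- That gave me the stall point: the smallest of c(electrophile), c(nucleophile) and the mean of c(nucleophile) and c(free base), as a share of c(electrophile). For north-east it was 80.0%.
- Delta's stall point was 68.2% and epsilon's 85.0%; their last readings stood higher by 3.9 points on average, so I committed to 83.9% for north-east.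
- South's stall point was 100%, so I reckoned it by rate. Delta's first reading gave k near 23.1 L mol⁻¹ min⁻¹, which with equal partners left 2.64% of the electrophile, so 97.4% had reacted, a rise of 14 points over north-east.
- The forecast gave 83% (79% to 87%) for north-east, lower than mine, and 99% (94% to 100%) for south, higher than mine, said that it rises, and began “The plateaus point to a stall set by acid”.
- North-east gave 84.5% and south 97.9%; for the part of the electrophile that had reacted, with free base raised from its lowest to its highest value, the answer was it rises, by 13 points.

    electrophile + nucleophile → acid set free + target (k = 23.8 L mol⁻¹ min⁻¹)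
    nucleophile + acid set free ⇌ protonated nucleophile, settled at all times (K = 19000 L mol⁻¹)
    acid set free + free base ⇌ salt of the base, settled at all times (K = 88300 L mol⁻¹)
    2 nucleophile → homo dimer (k = 0.159 L mol⁻¹ min⁻¹)

- North-east passed its stall point of 80.0%, and at 80.0 min it held 2.15 mM of acid set free, unbound, beside 4.80 mM of protonated nucleophile. A flask like south but charged with 13 mM of nucleophile has the stall point 65.0%; it gave 64.7%, with 0% of its nucleophile and 35% of its free base left.

The data are calculated on assumed constants.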